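**Strategy.** The six-membered ring (C1–C6, bisabolane numbering) bears cis oxygens at C1 and C2 that lie between the methyl-bearing C3 and the chain-bearing C6, two carbons para to one another. This is the pattern of a para-disubstituted benzene that has been cis-dihydroxylated across one ortho/meta bond, so the ring is disconnected to flat, commercial 4-iodotoluene. A single enzymatic dearomatisation forms both C–O bonds and both carbinol stereocentres, and leaves a vinyl iodide at C6 for attaching the C7–C11 chain and the C3=C4 alkene for a later hydroxyl-directed epoxidation. Iodine, the largest halogen, is chosen to steer the enzyme. The remaining centres are relayed from this diol or set by reagent control.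

Key step: step 1

Assumption: bisabolane numbering is used for all intermediates (ring C1–C6 with C1 the ester carbon, C2 the carbinol, C3 methyl-bearing, C6 chain-bearing; chain C7–C11; C14 the methylene carbon on C7), and the 2-methylbutanoate is taken as (R), as the target SMILES specifies, from commercial (R)-2-methylbutanoic acid.

**Step 1**
Reactants: 1 4-iodotoluene
Product: 2 (1S,2S)-3-iodo-6-methylcyclohexa-3,5-diene-1,2-diol
Conditions: E. coli JM109(pDTG601A) whole cells expressing toluene dioxygenase, IPTG, air (O2), glucose feed, phosphate buffer pH 7, 30 °C; EtOAc extraction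
Reagents that add atoms: dioxygen, O=O
Why: Electrons from NADH pass through the reductase, the ferredoxin and the Rieske [2Fe–2S] cluster to the mononuclear non-heme iron (divalent in its reduced state), which binds O2 side-on and transfers both oxygen atoms to one face of the C1–C2 π bond of the bound arene, so that the two C–O bonds form suprafacially and the ring is dearomatised to a cis-dihydrodiol. The closest known reaction type is the dioxygenase cis-dihydroxylation of halobenzenes and of para-substituted halotoluenes. No ring is closed. Both new stereocentres (C1 and C2) are controlled by the active site, which should seat iodine where the halogen of a halobenzene binds, so that 2 has the same (1S,2S) sense as the halobenzene diols. Since the two oxidisable ring bonds are mirror images of each other in the substrate, the only selectivity needed is the iodine-versus-methyl discrimination (enantioselectivity), which rests on the greater size of iodine; the enantiomeric purity of 2 is to be checked by chiral HPLC and raised by recrystallisation before use. A recombinant host without the cis-diol dehydrogenase prevents rearomatisation to the catechol.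

**Step 2**
Reactants: 2 (1S,2S)-3-iodo-6-methylcyclohexa-3,5-diene-1,2-diol
Product: 3 (3aS,7aS)-4-iodo-2,2,7-trimethyl-3a,7a-dihydro-1,3-benzodioxole (acetonide of 2)
Conditions: 2,2-dimethoxypropane, p-TsOH·H2O (cat.), acetone, 0 °C; Et3N quench
Reagents that add atoms: 2,2-dimethoxypropane, COC(C)(C)OC
Why: Acid-catalysed transacetalisation closes the cis-fused dioxolane on the cis-diol without touching a stereocentre, and the short, cold, base-quenched protocol should avoid acid-induced dehydration of the diene diol to a phenol.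

**Step 3**
Reactants: 4 methyl (S)-oxirane-2-carboxylate (methyl (S)-glycidate); 5 2-methylprop-1-enylmagnesium bromide
Product: 6 methyl (S)-2-hydroxy-5-methylhex-4-enoate
Conditions: CuI (10 mol %), THF, −78 to −40 °C; aq. NH4Cl
Reagents that add atoms: none
Why: Copper-catalysed SN2 opening of the terminal epoxide by the alkenyl Grignard reagent should occur at the unsubstituted carbon (future C9) faster than addition to the ester at low temperature, so the (S)-carbinol carbon (future C8) comes unchanged from the chiral pool.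

**Step 4**
Reactants: 6 methyl (S)-2-hydroxy-5-methylhex-4-enoate
Product: 7 methyl (S)-2-(tert-butyldimethylsilyloxy)-5-methylhex-4-enoate
Conditions: TBSCl, imidazole, DMF, rt
Reagents that add atoms: tert-butyldimethylsilyl chloride, CC(C)(C)[Si](C)(C)Cl
Why: Imidazole-assisted silylation of a secondary α-hydroxy ester is routine, does not involve the stereocentre, and gives an ether that should withstand the Grignard, copper hydride and titanium steps that follow.

**Step 5**
Reactants: 7 methyl (S)-2-(tert-butyldimethylsilyloxy)-5-methylhex-4-enoate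
Product: 8 (S)-2-(tert-butyldimethylsilyloxy)-N-methoxy-N,5-dimethylhex-4-enamide (Weinreb amide; its acyl carbon is C7, the chain runs to C11)
Conditions: MeONHMe·HCl, iPrMgCl, THF, −20 to 0 °C
Reagents that add atoms: N,O-dimethylhydroxylamine hydrochloride, CNOC.Cl
Why: Aminolysis of the methyl ester by the magnesium amide of N,O-dimethylhydroxylamine (Weinreb amide synthesis) should proceed at low temperature without enolising the α-silyloxy stereocentre.

**Step 6**
Reactants: 3 (3aS,7aS)-4-iodo-2,2,7-trimethyl-3a,7a-dihydro-1,3-benzodioxole; 8 (S)-2-(tert-butyldimethylsilyloxy)-N-methoxy-N,5-dimethylhex-4-enamide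
Product: 10 (1R,2S,8S)-8-(tert-butyldimethylsilyloxy)-1,2-(isopropylidenedioxy)bisabola-3,5,10-trien-7-one, via dienylmagnesium chloride 9 (not isolated)
Conditions: iPrMgCl·LiCl, THF, −30 °C; then 8, −30 to 0 °C; aq. NH4Cl
Reagents that add atoms: none
Why: Iodine–magnesium exchange of the alkenyl iodide gives a cyclic alkenyl Grignard reagent that cannot β-eliminate the C1 oxygen (a ring allene would result), and its addition to the Weinreb amide should stop at the chelated tetrahedral magnesium adduct, which releases the ketone only on work-up, so no tertiary alcohol forms and C8 is not epimerised.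

**Step 7**
Reactants: 10 (1R,2S,8S)-8-(tert-butyldimethylsilyloxy)-1,2-(isopropylidenedioxy)bisabola-3,5,10-trien-7-one
Product: 12 (1R,2S,6R,8S)-8-(tert-butyldimethylsilyloxy)-1,2-(isopropylidenedioxy)bisabola-3,10-dien-7-one (acyl chain at C6 cis to the C1 and C2 oxygens), via copper enolate 11 (not isolated)
Conditions: [(Ph3P)CuH]6, degassed H2O (5 equiv), benzene/THF, rt
Reagents that add atoms: none
Why: Stryker-type conjugate reduction should deliver hydride to C5 (the 1,6-terminus C3 is fully substituted and flanked by the acetonide) to give the exocyclic copper enolate 11, which water protonates at C6 under kinetic control from the face opposite the pseudoaxial C1–O bond and the dioxolane ring, as in the kinetic protonation of exocyclic enols of 2-substituted cyclohexyl ketones, so the chain ends up cis to both ring oxygens.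

**Step 8**
Reactants: 12 (1R,2S,6R,8S)-8-(tert-butyldimethylsilyloxy)-1,2-(isopropylidenedioxy)bisabola-3,10-dien-7-one
Product: 13 (1R,2S,6S,8S)-8-(tert-butyldimethylsilyloxy)-1,2-(isopropylidenedioxy)bisabola-3,7(14),10-triene
Conditions: Cp2Ti(μ-Cl)(μ-CH2)AlMe2, pyridine (cat.), THF/toluene, −40 to 0 °C
Reagents that add atoms: Tebbe reagent Cp2Ti(μ-Cl)(μ-CH2)AlMe2, C1[Ti](C2C=CC=C2)(C2C=CC=C2)[Cl+][Al-]1(C)C
Why: Tebbe methylenation (cycloaddition of the titanium methylidene to the ketone, then cycloreversion to Cp2Ti=O) should convert the hindered, enolisable C7 ketone to the 1,1-disubstituted alkene without base, so the epimerisable C6 and C8 centres and the β-alkoxy ketone are not put at risk.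

**Step 9**
Reactants: 13 (1R,2S,6S,8S)-8-(tert-butyldimethylsilyloxy)-1,2-(isopropylidenedioxy)bisabola-3,7(14),10-triene
Product: 14 (1R,2S,6S,8S)-1,2-(isopropylidenedioxy)bisabola-3,7(14),10-trien-8-ol
Conditions: Bu4NF, THF, 0 °C to rt
Reagents that add atoms: none
Why: Fluoride cleavage of the secondary silyl ether is safe here because the substrate holds no ester or other fluoride- or base-sensitive group at this stage.

**Step 10**
Reactants: 14 (1R,2S,6S,8S)-1,2-(isopropylidenedioxy)bisabola-3,7(14),10-trien-8-ol; 15 angelic acid ((Z)-2-methylbut-2-enoic acid)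
Product: 17 (1R,2S,6S,8S)-8-angeloyloxy-1,2-(isopropylidenedioxy)bisabola-3,7(14),10-triene, via mixed anhydride 16 (not isolated)
Conditions: 15, 2,4,6-trichlorobenzoyl chloride, Et3N, toluene, rt; then 14, toluene, 75 °C
Reagents that add atoms: none
Why: Yamaguchi-type esterification through the mixed 2,4,6-trichlorobenzoic anhydride, run without a nucleophilic catalyst, is the established way to form angelates without Z-to-E isomerisation to the tiglate, and acylation at oxygen leaves C8 unchanged.

**Step 11**
Reactants: 17 (1R,2S,6S,8S)-8-angeloyloxy-1,2-(isopropylidenedioxy)bisabola-3,7(14),10-triene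
Product: 18 (1R,2S,6S,8S)-8-angeloyloxybisabola-3,7(14),10-triene-1,2-diol
Conditions: AcOH/H2O (4:1), 45 °C
Reagents that add atoms: none
Why: Acid-catalysed hydrolysis of the dioxolane under mild aqueous acetic acid should be tolerated by the ester and the three alkenes and affects no stereocentre.

**Step 12**
Reactants: 18 (1R,2S,6S,8S)-8-angeloyloxybisabola-3,7(14),10-triene-1,2-diol
Product: 19 (1R,2S,6S,8S)-8-angeloyloxy-2-(triethylsilyloxy)bisabola-3,7(14),10-trien-1-ol
Conditions: TESCl (1.05 equiv), imidazole, CH2Cl2, −40 °C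
Reagents that add atoms: chlorotriethylsilane, CC[Si](Cl)(CC)CC
Why: Kinetically controlled monosilylation should select O2, because with the C6 chain equatorial the C1 hydroxyl is axial and flanked by the branched C6 substituent, whereas the allylic C2 hydroxyl is pseudoequatorial and exposed.

**Step 13**
Reactants: 19 (1R,2S,6S,8S)-8-angeloyloxy-2-(triethylsilyloxy)bisabola-3,7(14),10-trien-1-ol; 20 (R)-2-methylbutanoic acid
Product: 22 (1R,2S,6S,8S)-8-angeloyloxy-1-[(2R)-2-methylbutanoyloxy]-2-(triethylsilyloxy)bisabola-3,7(14),10-triene, via mixed anhydride 21 (not isolated)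
Conditions: 20, 2,4,6-trichlorobenzoyl chloride, Et3N, THF, rt; then 19, DMAP, toluene, rt
Reagents that add atoms: none
Why: Yamaguchi esterification with DMAP should acylate the remaining hindered C1 hydroxyl through the acylpyridinium ion, a pathway that does not involve the α-carbon of the acid, so its (R) centre and C1 are retained.

**Step 14**
Reactants: 22 (1R,2S,6S,8S)-8-angeloyloxy-1-[(2R)-2-methylbutanoyloxy]-2-(triethylsilyloxy)bisabola-3,7(14),10-triene
Product: 23 (1R,2S,6S,8S)-8-angeloyloxy-1-[(2R)-2-methylbutanoyloxy]bisabola-3,7(14),10-trien-2-ol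
Conditions: HF·pyridine, pyridine, THF, 0 °C
Reagents that add atoms: none
Why: Buffered HF·pyridine removes the triethylsilyl ether under mildly acidic conditions, which should suppress 1,2-acyl migration from O1 to the freed O2 and leave both esters intact.

**Step 15**
Reactants: 23 (1R,2S,6S,8S)-8-angeloyloxy-1-[(2R)-2-methylbutanoyloxy]bisabola-3,7(14),10-trien-2-ol
Product: 24 (1R,2R,3R,4S,6S,8S)-8-angeloyloxy-3,4-epoxy-1-[(2R)-2-methylbutanoyloxy]bisabola-7(14),10-dien-2-ol
Conditions: VO(acac)2 (5 mol %), t-BuOOH (decane solution), CH2Cl2, 0 °C to rt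
Reagents that add atoms: tert-butyl hydroperoxide, CC(C)(C)OO
Why: In this hydroxyl-directed epoxidation the C2 alkoxide binds the vanadium alkyl peroxide and delivers oxygen to the C3=C4 bond on its own face, setting C3 and C4 syn to the hydroxyl, while the C10=C11 and C7=C14 alkenes and the angelate, which lack a free allylic hydroxyl, should not react.

**Step 16**
Reactants: 24 (1R,2R,3R,4S,6S,8S)-8-angeloyloxy-3,4-epoxy-1-[(2R)-2-methylbutanoyloxy]bisabola-7(14),10-dien-2-ol
Product: 25 (1R,2R,3R,4S,6S,8S,10R)-8-angeloyloxy-3,4:10,11-diepoxy-1-[(2R)-2-methylbutanoyloxy]bisabol-7(14)-en-2-ol (CNP0181486.1)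
Conditions: Shi ketone (1,2:4,5-di-O-isopropylidene-β-D-erythro-2,3-hexodiulo-2,6-pyranose, 1 equiv), Oxone (2KHSO5·KHSO4·K2SO4), NaHCO3, Bu4NHSO4 (cat.), MeCN/aq. Na2EDTA, pH 7.5–8, 0 °C
Reagents that add atoms: potassium peroxymonosulfate (active component of Oxone), [K+].[O-]S(=O)(=O)OO
Why: In the Shi asymmetric epoxidation the chiral dioxirane from the D-fructose-derived ketone should attack the electron-rich, unhindered trisubstituted C10=C11 alkene through the spiro transition state that gives (R) at the CH carbon of R–CH2–CH=CMe2 olefins (reagent control), while the 1,1-disubstituted C7=C14 alkene and the angelate react far more slowly and the near-neutral buffer spares the hydroxy ester.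

**Compound list**
1 | 4-iodotoluene | Cc1ccc(I)cc1 | starting material
2 | (1S,2S)-3-iodo-6-methylcyclohexa-3,5-diene-1,2-diol | IC1=CC=C(C)[C@H](O)[C@@H]1O | intermediate
3 | (3aS,7aS)-4-iodo-2,2,7-trimethyl-3a,7a-dihydro-1,3-benzodioxole | IC1=CC=C(C)[C@@H]2OC(C)(C)O[C@H]12 | intermediate
4 | methyl (S)-oxirane-2-carboxylate (methyl (S)-glycidate) | COC(=O)[C@@H]1CO1 | starting material
5 | 2-methylprop-1-enylmagnesium bromide | CC(C)=C[Mg]Br | starting material
6 | methyl (S)-2-hydroxy-5-methylhex-4-enoate | CC(C)=CC[C@H](O)C(=O)OC | intermediate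
7 | methyl (S)-2-(tert-butyldimethylsilyloxy)-5-methylhex-4-enoate | CC(C)=CC[C@H](O[Si](C)(C)C(C)(C)C)C(=O)OC | intermediate
8 | (S)-2-(tert-butyldimethylsilyloxy)-N-methoxy-N,5-dimethylhex-4-enamide | CC(C)=CC[C@H](O[Si](C)(C)C(C)(C)C)C(=O)N(C)OC | intermediate
9 | [(3aS,7aS)-2,2,7-trimethyl-3a,7a-dihydro-1,3-benzodioxol-4-yl]magnesium chloride (LiCl complex, formed in the flask) | Cl[Mg]C1=CC=C(C)[C@@H]2OC(C)(C)O[C@H]12 | intermediate
10 | (1R,2S,8S)-8-(tert-butyldimethylsilyloxy)-1,2-(isopropylidenedioxy)bisabola-3,5,10-trien-7-one | CC(C)=CC[C@H](O[Si](C)(C)C(C)(C)C)C(=O)C1=CC=C(C)[C@@H]2OC(C)(C)O[C@H]12 | intermediate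
11 | copper enolate of 12 (C6=C7 enolate, oxygen-bound monovalent copper, phosphine omitted, enolate geometry not assigned; formed in the flask) | CC(C)=CC[C@H](O[Si](C)(C)C(C)(C)C)C(O[Cu])=C1CC=C(C)[C@@H]2OC(C)(C)O[C@H]12 | intermediate
12 | (1R,2S,6R,8S)-8-(tert-butyldimethylsilyloxy)-1,2-(isopropylidenedioxy)bisabola-3,10-dien-7-one | CC(C)=CC[C@H](O[Si](C)(C)C(C)(C)C)C(=O)[C@@H]1CC=C(C)[C@@H]2OC(C)(C)O[C@H]12 | intermediate
13 | (1R,2S,6S,8S)-8-(tert-butyldimethylsilyloxy)-1,2-(isopropylidenedioxy)bisabola-3,7(14),10-triene | CC(C)=CC[C@H](O[Si](C)(C)C(C)(C)C)C(=C)[C@@H]1CC=C(C)[C@@H]2OC(C)(C)O[C@H]12 | intermediate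
14 | (1R,2S,6S,8S)-1,2-(isopropylidenedioxy)bisabola-3,7(14),10-trien-8-ol | CC(C)=CC[C@H](O)C(=C)[C@@H]1CC=C(C)[C@@H]2OC(C)(C)O[C@H]12 | intermediate
15 | angelic acid ((Z)-2-methylbut-2-enoic acid) | C/C=C(/C)C(=O)O | starting material
16 | angelic 2,4,6-trichlorobenzoic anhydride (formed in the flask) | C/C=C(/C)C(=O)OC(=O)c1c(Cl)cc(Cl)cc1Cl | intermediate
17 | (1R,2S,6S,8S)-8-angeloyloxy-1,2-(isopropylidenedioxy)bisabola-3,7(14),10-triene | CC(C)=CC[C@H](OC(=O)/C(C)=C\C)C(=C)[C@@H]1CC=C(C)[C@@H]2OC(C)(C)O[C@H]12 | intermediate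
18 | (1R,2S,6S,8S)-8-angeloyloxybisabola-3,7(14),10-triene-1,2-diol | CC(C)=CC[C@H](OC(=O)/C(C)=C\C)C(=C)[C@@H]1CC=C(C)[C@H](O)[C@@H]1O | intermediate
19 | (1R,2S,6S,8S)-8-angeloyloxy-2-(triethylsilyloxy)bisabola-3,7(14),10-trien-1-ol | CC(C)=CC[C@H](OC(=O)/C(C)=C\C)C(=C)[C@@H]1CC=C(C)[C@H](O[Si](CC)(CC)CC)[C@@H]1O | intermediate
20 | (R)-2-methylbutanoic acid | CC[C@@H](C)C(=O)O | starting material
21 | (R)-2-methylbutanoic 2,4,6-trichlorobenzoic anhydride (formed in the flask) | CC[C@@H](C)C(=O)OC(=O)c1c(Cl)cc(Cl)cc1Cl | intermediate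
22 | (1R,2S,6S,8S)-8-angeloyloxy-1-[(2R)-2-methylbutanoyloxy]-2-(triethylsilyloxy)bisabola-3,7(14),10-triene | CC(C)=CC[C@H](OC(=O)/C(C)=C\C)C(=C)[C@@H]1CC=C(C)[C@H](O[Si](CC)(CC)CC)[C@@H]1OC(=O)[C@H](C)CC | intermediate
23 | (1R,2S,6S,8S)-8-angeloyloxy-1-[(2R)-2-methylbutanoyloxy]bisabola-3,7(14),10-trien-2-ol | CC(C)=CC[C@H](OC(=O)/C(C)=C\C)C(=C)[C@@H]1CC=C(C)[C@H](O)[C@@H]1OC(=O)[C@H](C)CC | intermediate
24 | (1R,2R,3R,4S,6S,8S)-8-angeloyloxy-3,4-epoxy-1-[(2R)-2-methylbutanoyloxy]bisabola-7(14),10-dien-2-ol | CC(C)=CC[C@H](OC(=O)/C(C)=C\C)C(=C)[C@@H]1C[C@@H]2O[C@]2(C)[C@H](O)[C@@H]1OC(=O)[C@H](C)CC | intermediate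
25 | (1R,2R,3R,4S,6S,8S,10R)-8-angeloyloxy-3,4:10,11-diepoxy-1-[(2R)-2-methylbutanoyloxy]bisabol-7(14)-en-2-ol (CNP0181486.1) | C=C([C@H](C[C@H]1OC1(C)C)OC(=O)/C(C)=C\C)[C@@H]1C[C@@H]2O[C@]2(C)[C@H](O)[C@@H]1OC(=O)[C@H](C)CC | target

**Step count.** Total: 16 steps. Longest linear sequence: 14 steps (steps 3–16, from methyl (S)-glycidate); the arene branch runs through 13 steps (steps 1, 2 and 6–16).

**Steps most likely to fail**

Step 7. Hydride may add in the 1,6- or 1,2-sense, the enolate may be protonated on the wrong face of C6, or it may expel the C1 oxygen on the way to an arene. Fallback: starting from 10, rhodium-catalysed 1,4-hydrosilylation (RhCl(PPh3)3, Et3SiH, benzene, 50 °C) would give the isolable triethylsilyl enol ether F1. C-protonation of this enol ether under acidic, enolate-free conditions (HF·pyridine, THF, −40 °C) would then set C6 in a separate operation and rejoin the route at 12. If substrate control is still inadequate, a chiral N-triflyl phosphoramide with phenol as the proton source could be used for that protonation instead.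

Step 12. Silylation may fail to distinguish O2 from O1, or the silyl group may migrate to O1 during the following acylation. Fallback: starting from 18, oxidation of the allylic C2 hydroxyl alone (MnO2, CH2Cl2, rt) would give the hydroxy enone F2. Yamaguchi acylation of its single hydroxyl with 20 would give the acyloxy enone F3. Luche reduction (NaBH4, CeCl3·7H2O, MeOH, −78 °C), with hydride entering anti to the axial C1 acyloxy group, would return the cis C2 alcohol and rejoin the route at 23 without any silyl group.

Step 8. The titanium reagent may enolise the hindered ketone toward C6 (epimerisation, then loss of the C1 oxygen) in place of methylene transfer. Fallback: starting from 12, addition of the non-basic organocerium reagent made from Me3SiCH2Li and CeCl3 (THF, −78 °C) would give the β-hydroxysilane F4, and Peterson elimination (KH, THF, 0 °C) would rejoin the route at 13.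

**Further compounds**
F1 | step 7 | (1R,2S,8S)-8-(tert-butyldimethylsilyloxy)-1,2-(isopropylidenedioxy)-7-(triethylsilyloxy)bisabola-3,6,10-triene (C6=C7 geometry not defined) | CC(C)=CC[C@H](O[Si](C)(C)C(C)(C)C)C(O[Si](CC)(CC)CC)=C1CC=C(C)[C@@H]2OC(C)(C)O[C@H]12
F2 | step 12 | (1R,6S,8S)-8-angeloyloxy-1-hydroxybisabola-3,7(14),10-trien-2-one | CC(C)=CC[C@H](OC(=O)/C(C)=C\C)C(=C)[C@@H]1CC=C(C)C(=O)[C@@H]1O
F3 | step 12 | (1R,6S,8S)-8-angeloyloxy-1-[(2R)-2-methylbutanoyloxy]bisabola-3,7(14),10-trien-2-one | CC(C)=CC[C@H](OC(=O)/C(C)=C\C)C(=C)[C@@H]1CC=C(C)C(=O)[C@@H]1OC(=O)[C@H](C)CC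
F4 | step 8 | 8-(tert-butyldimethylsilyloxy)-1,2-(isopropylidenedioxy)-14-(trimethylsilyl)bisabola-3,10-dien-7-ol (C7 configuration not defined, other centres as in 12) | CC(C)=CC[C@H](O[Si](C)(C)C(C)(C)C)C(O)(C[Si](C)(C)C)[C@@H]1CC=C(C)[C@@H]2OC(C)(C)O[C@H]12
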